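**Plan**

- Retrosynthesis: in the non-aromatic chromene unit the aryl-O–C8a ketal bond and the C4a=C4 alkene are removed first, which leaves a phenol beside an 8-aryl-8-methoxy-2-phenyl-tetrahydrochromen-5-one. Its dihydropyran is then cut at C4a–C4, C4–C3 and O1–C2 into a 6-aryl-5,6-dimethoxycyclohex-4-ene-1,3-dione, formaldehyde and styrene. The dione goes back through a quinol methyl ether to the bond between flavan C6 and the methoxy-flanked carbonyl carbon of 2,6-dimethoxybenzoquinone.
- Enabling feature: the bridge O1–C2(Ph)–C3–C4 of that ring joins a carbonyl oxygen (on C8a) and the methylene carbon (C4a) of a cyclic 1,3-dione, so C4 is a formaldehyde carbon and C3–C2 are the two carbons of styrene.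
- Forward order: flavan rings (chromone from 3,4,5-trimethoxyphenol, conjugate phenylation, reduction), aryl–quinone C–C bond, O-methylation and mono-hydrolysis to the dione, three-component pyran annulation, closure of the dihydrobenzofuran ketal ring together with the enone alkene, desilylation.
- Stereochemistry: flavan C2 from a chiral palladium catalyst; C4 from axial hydride delivery followed by Mitsunobu inversion; the quaternary carbon arises without control in the hydrolysis and the needed epimer is separated; the phenyl carbon of the new pyran is set in the key step by the neighbouring quaternary carbon; the ketal carbon follows from the enforced cis fusion of the five-membered ring.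

Key step: step 14

Assumption: the (R)-pyridine–oxazoline ligand is taken to give the 2S flavanone, by analogy with the facial preference of this catalyst on cyclic enones; if the opposite sense is found, the (S)-ligand is used.

Abbreviation: Ar = (2S,4R)-4-(tert-butyldimethylsilyloxy)-7,8-dimethoxy-5-(methoxymethoxy)-2-phenylchroman-6-yl. Locants follow chroman/chromene numbering of the unit concerned.

**Route**

Step 1
Reactants: 1 3,4,5-trimethoxyphenol
Product: 2 1,2,3,5-tetramethoxybenzene
Conditions: MeI, K2CO3, acetone, reflux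
Reagents that add atoms: iodomethane, CI
Why: Williamson O-methylation of the phenoxide, the only nucleophilic site present.

Step 2
Reactants: 2 1,2,3,5-tetramethoxybenzene
Product: 3 1-(2-hydroxy-3,4,6-trimethoxyphenyl)ethan-1-one
Conditions: AcCl, AlCl3 (2.5 equiv), CH2Cl2, 0 °C to rt; then H2O
Reagents that add atoms: acetyl chloride, CC(=O)Cl
Why: Friedel–Crafts acylation at one of the two equivalent free positions, then AlCl3-chelate-assisted cleavage of the ortho methoxy group crowded between the acetyl group and a second methoxy group, the regiochemistry established for this acetophenone series, which frees the hydroxyl that becomes the pyran oxygen.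

Step 3
Reactants: 3 1-(2-hydroxy-3,4,6-trimethoxyphenyl)ethan-1-one
Product: 5 5,7,8-trimethoxy-4H-chromen-4-one, via enaminone 4 (not isolated)
Conditions: Me2NCH(OMe)2, toluene, 100 °C; then conc. HCl, CH2Cl2, 40 °C
Reagents that add atoms: N,N-dimethylformamide dimethyl acetal, COC(OC)N(C)C
Why: condensation of the acetyl methyl group with the amide acetal gives the enaminone, and acid then drives addition of the phenol to its β-carbon with loss of dimethylamine, the standard enaminone route to 2,3-unsubstituted chromones.

Step 4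
Reactants: 5 5,7,8-trimethoxy-4H-chromen-4-one
Product: 6 5-hydroxy-7,8-dimethoxy-4H-chromen-4-one
Conditions: BCl3, CH2Cl2, −78 to 0 °C; then H2O
Reagents that add atoms: none
Why: chelation-directed ether cleavage, in which boron bound to the carbonyl oxygen activates only the peri 5-methoxy group and leaves the 7- and 8-methoxy groups intact.

Step 5
Reactants: 6 5-hydroxy-7,8-dimethoxy-4H-chromen-4-one
Product: 7 7,8-dimethoxy-5-(methoxymethoxy)-4H-chromen-4-one
Conditions: NaH, MOMCl, DMF, 0 °C to rt
Reagents that add atoms: chloromethyl methyl ether, COCCl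
Why: alkylation of the sodium phenoxide (a strong base is needed because the 5-hydroxyl is hydrogen-bonded to the carbonyl) installs an acetal that later directs lithiation and can be removed without protic acid.

Step 6
Reactants: 7 7,8-dimethoxy-5-(methoxymethoxy)-4H-chromen-4-one; 8 phenylboronic acid
Product: 9 (2S)-7,8-dimethoxy-5-(methoxymethoxy)-2-phenylchroman-4-one
Conditions: Pd(OCOCF3)2 (5 mol %), (R)-t-BuPyOx [(R)-4-tert-butyl-2-(pyridin-2-yl)-4,5-dihydrooxazole] (6 mol %), NH4PF6 (30 mol %), H2O (5 equiv), ClCH2CH2Cl, 60 °C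
Reagents that add atoms: none
Why: asymmetric conjugate addition of an arylboronic acid to a chromone under divalent palladium and pyridine–oxazoline catalysis, in which the ligand-controlled face of aryl–palladium insertion into C2=C3 sets C2 as S and protonolysis of the palladium enolate releases the flavanone.

Step 7
Reactants: 9 (2S)-7,8-dimethoxy-5-(methoxymethoxy)-2-phenylchroman-4-one
Product: 10 (2S,4S)-7,8-dimethoxy-5-(methoxymethoxy)-2-phenylchroman-4-ol (2,4-cis)
Conditions: NaBH4, MeOH/THF, 0 °C
Reagents that add atoms: none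
Why: borohydride reduction in which hydride adds along the axial trajectory of the half-chair that carries the 2-phenyl group equatorial, giving the equatorial 2,4-cis alcohol (4S), the general outcome for flavanones.

Step 8
Reactants: 10 (2S,4S)-7,8-dimethoxy-5-(methoxymethoxy)-2-phenylchroman-4-ol
Product: 11 (2S,4R)-7,8-dimethoxy-5-(methoxymethoxy)-2-phenylchroman-4-yl 4-nitrobenzoate (2,4-trans)
Conditions: 4-O2NC6H4CO2H, PPh3, DIAD, THF, 0 °C to rt
Reagents that add atoms: 4-nitrobenzoic acid, O=C(O)c1ccc(cc1)[N+](=O)[O-]
Why: Mitsunobu esterification inverts C4 by SN2 displacement of the oxyphosphonium group to give the 2,4-trans (4R) ester, and axial attack with relief of peri strain against the 5-substituent favours the same isomer even if some ionisation occurs.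

Step 9
Reactants: 11 (2S,4R)-7,8-dimethoxy-5-(methoxymethoxy)-2-phenylchroman-4-yl 4-nitrobenzoate
Product: 12 (2S,4R)-7,8-dimethoxy-5-(methoxymethoxy)-2-phenylchroman-4-ol
Conditions: K2CO3, MeOH, rt
Reagents that add atoms: none
Why: base-catalysed transesterification removes the nitrobenzoate at the acyl carbon, so the C4–O bond and the trans configuration stay untouched.

Step 10
Reactants: 12 (2S,4R)-7,8-dimethoxy-5-(methoxymethoxy)-2-phenylchroman-4-ol
Product: 13 (2S,4R)-4-(tert-butyldimethylsilyloxy)-7,8-dimethoxy-5-(methoxymethoxy)-2-phenylchroman (Ar–H)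
Conditions: TBSOTf, 2,6-lutidine, CH2Cl2, −78 to 0 °C
Reagents that add atoms: tert-butyldimethylsilyl trifluoromethanesulfonate, CC(C)(C)[Si](C)(C)OS(=O)(=O)C(F)(F)F
Why: silylation of the hindered pseudo-axial alcohol with the silyl triflate gives an ether that withstands the organolithium, hydride base and hydroxide used afterwards.

Step 11
Reactants: 13 Ar–H; 14 2,6-dimethoxy-1,4-benzoquinone
Product: 16 4-Ar-4-hydroxy-3,5-dimethoxycyclohexa-2,5-dien-1-one, via aryllithium 15 (not isolated)
Conditions: n-BuLi (1.1 equiv), THF, 0 °C; then added to 14, THF, −78 °C; aq. NH4Cl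
Reagents that add atoms: none
Why: directed ortho-metalation at the only aromatic C–H of ring A, flanked by the OMOM and OMe groups, then 1,2-addition of the aryllithium to the quinone carbonyl that lies between the two methoxy-bearing carbons, the more electrophilic one because the other carbonyl is a doubly vinylogous ester.

Step 12
Reactants: 16 4-Ar-4-hydroxy-3,5-dimethoxycyclohexa-2,5-dien-1-one
Product: 17 4-Ar-3,4,5-trimethoxycyclohexa-2,5-dien-1-one
Conditions: NaH, MeI, THF/DMF, 0 °C to rt
Reagents that add atoms: iodomethane, CI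
Why: Williamson methylation of the tertiary quinol alkoxide, the only acidic site in the molecule.

Step 13
Reactants: 17 4-Ar-3,4,5-trimethoxycyclohexa-2,5-dien-1-one
Product: 18 (6S)-6-Ar-5,6-dimethoxycyclohex-4-ene-1,3-dione (drawn as the diketone; largely enolised)
Conditions: LiOH, THF/H2O, 50 °C; then aq. HCl to pH 4, 0 °C; chromatographic separation of the C6 epimers
Reagents that add atoms: lithium hydroxide, [Li+].[OH-]
Why: vinylogous ester saponification (conjugate addition of hydroxide, loss of methoxide) stops after one methoxy group because the product is a delocalised vinylogous carboxylate; the two enol ethers differ only through the distant flavan stereocentres, so both epimers at the new quaternary carbon are expected in similar amounts and the 6S epimer is isolated.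

Step 14
Reactants: 18 (6S)-6-Ar-5,6-dimethoxycyclohex-4-ene-1,3-dione; 19 formaldehyde (supplied as paraformaldehyde); 20 styrene
Product: 22 (2S,8S)-8-Ar-7,8-dimethoxy-2-phenyl-2,3,4,8-tetrahydro-5H-chromen-5-one, via methylene dione 21 (not isolated)
Conditions: (CH2O)n, styrene (10 equiv), ethylenediammonium diacetate (20 mol %), MeCN, 80 °C, sealed tube
Reagents that add atoms: none
Why: The ammonium acetate catalyst condenses formaldehyde with the acidic C2 methylene of 18 (Knoevenagel) to the 2-methylene-1,3-dione 21, whose C=C–C=O unit adds to styrene as an electron-poor 1-oxadiene in an asynchronous inverse-electron-demand hetero-Diels–Alder reaction, the C–C bond to the styrene terminus running ahead of the O–C bond to the benzylic carbon; the closest known reaction type is the three-component domino Knoevenagel/hetero-Diels–Alder reaction of cyclic 1,3-diones with formaldehyde and styrenes. The dihydropyran ring closes by this [4+2] cycloaddition: C4a–C4 forms in the condensation, C4–C3 and O1–C2 in the cycloaddition. The new stereocentre C2 is controlled by the adjacent quaternary carbon, whose bulky aryl group shields one face of the flat oxadiene, so styrene should approach the methoxy-bearing face with phenyl endo, the usual orientation of styrenes on oxadienes, and this combination gives 2S. The step also needs closure through the oxygen of the ketone next to the quaternary carbon and not through the vinylogous ester carbonyl; the ketone is the better heterodiene partner, as in alkylidene β-keto esters where the ester carbonyl stays out, and this mode leaves the methoxy enone intact and gives the more stable cross-conjugated dienone. A large excess of styrene keeps 21 from being captured by a second molecule of 18.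

Step 15
Reactants: 22 (2S,8S)-8-Ar-7,8-dimethoxy-2-phenyl-2,3,4,8-tetrahydro-5H-chromen-5-one
Product: 24 (2S,8S)-8-[(2S,4R)-4-(tert-butyldimethylsilyloxy)-5-hydroxy-7,8-dimethoxy-2-phenylchroman-6-yl]-7,8-dimethoxy-2-phenyl-2,3,4,8-tetrahydro-5H-chromen-5-one, via aryl trimethylsilyl ether 23 (not isolated)
Conditions: Me3SiOTf, 2,2'-bipyridyl, CH2Cl2, 0 °C to rt; then H2O
Reagents that add atoms: none
Why: the silyl triflate–bipyridyl pair activates only the acetal oxygens of the MOM group and turns the aryl MOM ether into the aryl silyl ether, which water hydrolyses, a non-protic acetal cleavage that spares the TBS ether, the enol ethers and the benzylic C–O bonds.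

Step 16
Reactants: 24 the phenol from step 15
Product: 25 pentacyclic seleno ketal (phenol oxygen bonded to C8a of the chromenone unit, PhSe on C4a trans to that oxygen, dihydrobenzofuran cis-fused)
Conditions: PhSeCl, K2CO3, CH2Cl2, −78 °C
Reagents that add atoms: phenylselenenyl chloride, Cl[Se]c1ccccc1
Why: phenylselenoetherification, in which the selenium electrophile attacks the tetrasubstituted enol ether at C4a from the face opposite the aryl group and the phenol captures the oxocarbenium ion at C8a in a 5-exo closure; the tether permits only the cis-fused dihydrobenzofuran, so the quaternary carbon fixes the ketal configuration.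

Step 17
Reactants: 25 pentacyclic seleno ketal
Product: 27 4-O-tert-butyldimethylsilyl-6''-demethoxyneocalycopterone, via selenoxide 26 (not isolated)
Conditions: H2O2 (30% aq.), pyridine, CH2Cl2, 0 °C to rt
Reagents that add atoms: none
Why: oxidation to the selenoxide and its syn elimination (selenoxide elimination of an α-seleno ketone) can only take a hydrogen from C4, since the other carbons next to C4a bear none, and so gives the C4a=C4 enone.

Step 18
Reactants: 27 4-O-tert-butyldimethylsilyl-6''-demethoxyneocalycopterone
Product: 28 6''-demethoxyneocalycopterone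
Conditions: Bu4NF, AcOH, THF, 0 °C to rt
Reagents that add atoms: none
Why: fluoride cleaves the silyl ether, and the acetic acid buffer keeps the medium from removing the enone γ-hydrogens or ionising the benzylic alcohol, so no stereocentre is affected.

**Compound list**

1 | 3,4,5-trimethoxyphenol | COc1cc(O)cc(OC)c1OC | starting material
2 | 1,2,3,5-tetramethoxybenzene | COc1cc(OC)c(OC)c(OC)c1 | intermediate
3 | 1-(2-hydroxy-3,4,6-trimethoxyphenyl)ethan-1-one | CC(=O)c1c(O)c(OC)c(OC)cc1OC | intermediate
4 | (E)-3-(dimethylamino)-1-(2-hydroxy-3,4,6-trimethoxyphenyl)prop-2-en-1-one (enaminone, not isolated) | CN(C)/C=C/C(=O)c1c(O)c(OC)c(OC)cc1OC | intermediate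
5 | 5,7,8-trimethoxy-4H-chromen-4-one | COc1cc(OC)c2c(=O)ccoc2c1OC | intermediate
6 | 5-hydroxy-7,8-dimethoxy-4H-chromen-4-one | COc1cc(O)c2c(=O)ccoc2c1OC | intermediate
7 | 7,8-dimethoxy-5-(methoxymethoxy)-4H-chromen-4-one | COCOc1cc(OC)c(OC)c2occc(=O)c12 | intermediate
8 | phenylboronic acid | OB(O)c1ccccc1 | starting material
9 | (2S)-7,8-dimethoxy-5-(methoxymethoxy)-2-phenylchroman-4-one | COCOc1cc(OC)c(OC)c2O[C@H](c3ccccc3)CC(=O)c12 | intermediate
10 | (2S,4S)-7,8-dimethoxy-5-(methoxymethoxy)-2-phenylchroman-4-ol (cis) | COCOc1cc(OC)c(OC)c2O[C@H](c3ccccc3)C[C@H](O)c12 | intermediate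
11 | (2S,4R)-7,8-dimethoxy-5-(methoxymethoxy)-2-phenylchroman-4-yl 4-nitrobenzoate (trans) | COCOc1cc(OC)c(OC)c2O[C@H](c3ccccc3)C[C@@H](OC(=O)c3ccc(cc3)[N+](=O)[O-])c12 | intermediate
12 | (2S,4R)-7,8-dimethoxy-5-(methoxymethoxy)-2-phenylchroman-4-ol (trans) | COCOc1cc(OC)c(OC)c2O[C@H](c3ccccc3)C[C@@H](O)c12 | intermediate
13 | (2S,4R)-4-(tert-butyldimethylsilyloxy)-7,8-dimethoxy-5-(methoxymethoxy)-2-phenylchroman (Ar–H) | COCOc1cc(OC)c(OC)c2O[C@H](c3ccccc3)C[C@@H](O[Si](C)(C)C(C)(C)C)c12 | intermediate
14 | 2,6-dimethoxy-1,4-benzoquinone | COC1=CC(=O)C=C(OC)C1=O | starting material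
15 | 6-lithio derivative of 13 (Ar–Li, not isolated) | [Li]c1c(OCOC)c2c(c(OC)c1OC)O[C@H](c3ccccc3)C[C@H]2O[Si](C)(C)C(C)(C)C | intermediate
16 | 4-Ar-4-hydroxy-3,5-dimethoxycyclohexa-2,5-dien-1-one | COC1=CC(=O)C=C(OC)C1(O)c1c(OCOC)c2c(c(OC)c1OC)O[C@H](c3ccccc3)C[C@H]2O[Si](C)(C)C(C)(C)C | intermediate
17 | 4-Ar-3,4,5-trimethoxycyclohexa-2,5-dien-1-one | COC1=CC(=O)C=C(OC)C1(OC)c1c(OCOC)c2c(c(OC)c1OC)O[C@H](c3ccccc3)C[C@H]2O[Si](C)(C)C(C)(C)C | intermediate
18 | (6S)-6-Ar-5,6-dimethoxycyclohex-4-ene-1,3-dione | COC1=CC(=O)CC(=O)[C@]1(OC)c1c(OCOC)c2c(c(OC)c1OC)O[C@H](c3ccccc3)C[C@H]2O[Si](C)(C)C(C)(C)C | intermediate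
19 | formaldehyde (supplied as paraformaldehyde) | C=O | starting material
20 | styrene | C=Cc1ccccc1 | starting material
21 | (6S)-6-Ar-5,6-dimethoxy-2-methylenecyclohex-4-ene-1,3-dione (not isolated) | COC1=CC(=O)C(=C)C(=O)[C@]1(OC)c1c(OCOC)c2c(c(OC)c1OC)O[C@H](c3ccccc3)C[C@H]2O[Si](C)(C)C(C)(C)C | intermediate
22 | (2S,8S)-8-Ar-7,8-dimethoxy-2-phenyl-2,3,4,8-tetrahydro-5H-chromen-5-one | COC1=CC(=O)C2=C(O[C@H](c3ccccc3)CC2)[C@]1(OC)c1c(OCOC)c2c(c(OC)c1OC)O[C@H](c3ccccc3)C[C@H]2O[Si](C)(C)C(C)(C)C | intermediate
23 | O-trimethylsilyl ether of phenol 24 (not isolated) | COC1=CC(=O)C2=C(O[C@H](c3ccccc3)CC2)[C@]1(OC)c1c(O[Si](C)(C)C)c2c(c(OC)c1OC)O[C@H](c3ccccc3)C[C@H]2O[Si](C)(C)C(C)(C)C | intermediate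
24 | (2S,8S)-8-[(2S,4R)-4-(tert-butyldimethylsilyloxy)-5-hydroxy-7,8-dimethoxy-2-phenylchroman-6-yl]-7,8-dimethoxy-2-phenyl-2,3,4,8-tetrahydro-5H-chromen-5-one | COC1=CC(=O)C2=C(O[C@H](c3ccccc3)CC2)[C@]1(OC)c1c(O)c2c(c(OC)c1OC)O[C@H](c3ccccc3)C[C@H]2O[Si](C)(C)C(C)(C)C | intermediate
25 | pentacyclic seleno ketal (PhSe on C4a trans to the aryl oxygen on C8a) | COC1=CC(=O)[C@]2([Se]c5ccccc5)CC[C@@H](c3ccccc3)O[C@]23Oc2c4c(c(OC)c(OC)c2[C@]13OC)O[C@H](c1ccccc1)C[C@H]4O[Si](C)(C)C(C)(C)C | intermediate
26 | selenoxide of 25 (not isolated; both configurations at selenium) | COC1=CC(=O)[C@]2([Se](=O)c5ccccc5)CC[C@@H](c3ccccc3)O[C@]23Oc2c4c(c(OC)c(OC)c2[C@]13OC)O[C@H](c1ccccc1)C[C@H]4O[Si](C)(C)C(C)(C)C | intermediate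
27 | 4-O-tert-butyldimethylsilyl-6''-demethoxyneocalycopterone | COC1=CC(=O)C2=CC[C@@H](c3ccccc3)O[C@]23Oc2c4c(c(OC)c(OC)c2[C@]13OC)O[C@H](c1ccccc1)C[C@H]4O[Si](C)(C)C(C)(C)C | intermediate
28 | 6''-demethoxyneocalycopterone | COC1=CC(=O)C2=CC[C@@H](c3ccccc3)O[C@]23Oc2c4c(c(OC)c(OC)c2[C@]13OC)O[C@H](c1ccccc1)C[C@H]4O | target

**Step count and risks**

Total: 18 steps. Longest linear sequence: 18 steps (1 to 28).

Step 14. The annulation may lose control at the phenyl-bearing carbon (exo approach of styrene, or approach past the aryl group), may close through the vinylogous ester oxygen, or the methylene dione may be intercepted by a second dione molecule. The fallback sets out from 18 and returns at 22, and takes the phenyl stereocentre from a reagent instead of from the cycloaddition. Three-component reductive alkylation of 18 with (S)-3-phenyl-3-(triethylsilyloxy)propanal and a Hantzsch ester under L-proline catalysis (Knoevenagel condensation, then conjugate transfer hydrogenation) should give the 2-(3-silyloxy-3-phenylpropyl) dione F1. Pyridinium p-toluenesulfonate in methanol removes only the triethylsilyl group to give the hydroxy dione F2. Warming F2 with the same acid in toluene over molecular sieves closes the hemiketal and dehydrates it to 22; the benzylic C–O bond is never broken, so the S configuration is retained, and reversible hemiketal formation lets the cross-conjugated isomer accumulate.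

Step 16. The selenium electrophile may instead attack the methine carbon of the methoxy enone (substitution without ketal formation), or the addition may be reversed by chloride. The fallback sets out from 24 and returns at 27 without an electrophilic attack on the enol ether. A catalytic amount of DBU (1,8-diazabicyclo[5.4.0]undec-7-ene) should close the ring by intramolecular oxa-Michael addition of the phenoxide to C8a, giving the saturated ketal ketone F3 (either configuration at C4a). Soft enolisation with Me3SiOTf and Et3N gives the silyl dienol ether F4. Saegusa–Ito oxidation with Pd(OAc)2 (divalent palladium, MeCN, rt) then introduces the C4a=C4 alkene by β-hydride elimination from C4 and gives 27.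

Step 11. The hindered aryllithium may reduce the quinone by electron transfer, or add at the unhindered carbonyl. The fallback sets out from 13 and returns at 17, and builds the quinol ether by biaryl coupling and oxidative dearomatisation. Lithiation of 13 as before and transmetalation with ZnCl2 gives the arylzinc chloride F5. Negishi coupling with (4-bromo-3,5-dimethoxyphenoxy)(tert-butyl)dimethylsilane under Pd2(dba)3 and SPhos (zerovalent palladium with a biarylphosphine suited to four ortho alkoxy groups) gives the biaryl bis-silyl ether F6. K2CO3 in methanol cleaves only the aryl silyl ether to the biaryl phenol F7. PhI(OAc)2 in methanol oxidises the phenol, and methanol adds at the aryl-bearing para carbon to give 17 directly.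

**Further compounds**

F1 | step 14 | (6S)-6-Ar-5,6-dimethoxy-2-[(3S)-3-phenyl-3-(triethylsilyloxy)propyl]cyclohex-4-ene-1,3-dione (drawn as the diketone) | COC1=CC(=O)C(CC[C@H](O[Si](CC)(CC)CC)c3ccccc3)C(=O)[C@]1(OC)c1c(OCOC)c2c(c(OC)c1OC)O[C@H](c3ccccc3)C[C@H]2O[Si](C)(C)C(C)(C)C
F2 | step 14 | (6S)-6-Ar-2-[(3S)-3-hydroxy-3-phenylpropyl]-5,6-dimethoxycyclohex-4-ene-1,3-dione | COC1=CC(=O)C(CC[C@H](O)c3ccccc3)C(=O)[C@]1(OC)c1c(OCOC)c2c(c(OC)c1OC)O[C@H](c3ccccc3)C[C@H]2O[Si](C)(C)C(C)(C)C
F3 | step 16 | saturated ketal ketone (4a,4-dihydro-27; C4a unassigned) | COC1=CC(=O)C2CC[C@@H](c3ccccc3)O[C@]23Oc2c4c(c(OC)c(OC)c2[C@]13OC)O[C@H](c1ccccc1)C[C@H]4O[Si](C)(C)C(C)(C)C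
F4 | step 16 | trimethylsilyl dienol ether of F3 | COC1=CC(O[Si](C)(C)C)=C2CC[C@@H](c3ccccc3)O[C@]23Oc2c4c(c(OC)c(OC)c2[C@]13OC)O[C@H](c1ccccc1)C[C@H]4O[Si](C)(C)C(C)(C)C
F5 | step 11 | arylzinc chloride Ar–ZnCl | Cl[Zn]c1c(OCOC)c2c(c(OC)c1OC)O[C@H](c3ccccc3)C[C@H]2O[Si](C)(C)C(C)(C)C
F6 | step 11 | 6-[4-(tert-butyldimethylsilyloxy)-2,6-dimethoxyphenyl] derivative of 13 | COc1cc(O[Si](C)(C)C(C)(C)C)cc(OC)c1-c1c(OCOC)c2c(c(OC)c1OC)O[C@H](c3ccccc3)C[C@H]2O[Si](C)(C)C(C)(C)C
F7 | step 11 | 4-Ar-3,5-dimethoxyphenol | COc1cc(O)cc(OC)c1-c1c(OCOC)c2c(c(OC)c1OC)O[C@H](c3ccccc3)C[C@H]2O[Si](C)(C)C(C)(C)C
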